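**Strategy.** The target is cut at its methylene bridge into wailupemycin F (the tetralone half) and wailupemycin G, which is the dehydration product of F, so one tetralone serves both halves. Ring B of the tetralone is made in one flask from an acyclic (S)-β-hydroxy Weinreb amide and 3-(benzyloxy)benzyne. The C4 carbanion, activated by pyrone C6, adds to the aryne at C4a. The resulting C8a aryllithium, held ortho to the C8 oxygen, then closes ring B by acylation at C1. The step exploits the contiguous C8(O)–C8a(acyl)–C4a(alkyl) pattern of ring A and the acidity of C4–H. The precursor is a 6-alkyl-4-benzyloxy-2-pyrone carrying the C3 carbinol and the C1 amide.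

Key step: step 7

Remarks on the chemistry: atom numbers follow the tetralone (C1 carbonyl, C3 carbinol, C4 methine, C4a and C8a ring fusion, C8 phenol carbon); ring A is the benzene ring and ring B the cyclohexanone ring. (S)-3,3′-Br2-BINOL is assumed to send the allyl group to the Si face of the phenacyl ketone in step 3; if the sense is the opposite, the (R)-diol is used and nothing else changes.

Step 1
Reactants: 1 4-hydroxy-6-methyl-2H-pyran-2-one
Product: 2 4-(benzyloxy)-6-methyl-2H-pyran-2-one
Conditions: BnBr, K2CO3, DMF, rt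
Reagents that add atoms: benzyl bromide, BrCc1ccccc1
Why: Williamson-type O-benzylation of the acidic vinylogous acid at O4 should mask the pyrone hydroxyl as a vinylogous benzyl ester that survives amide bases and is removed by hydrogenolysis at the end.

Step 2
Reactants: 2 4-(benzyloxy)-6-methyl-2H-pyran-2-one; 3 methyl benzoate
Product: 5 4-(benzyloxy)-6-(2-oxo-2-phenylethyl)-2H-pyran-2-one, via pyronylmethyllithium 4 (not isolated)
Conditions: LiN(iPr)2 (2.1 equiv), THF, −78 °C; then 3, −78 → −20 °C; 1 M HCl
Reagents that add atoms: none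
Why: Lateral (vinylogous) lithiation of the C6 methyl group followed by Claisen-type acylation should give the phenacyl pyrone, the second equivalent of base storing the more acidic product as its enolate so that it cannot be attacked again.

Step 3
Reactants: 5 4-(benzyloxy)-6-(2-oxo-2-phenylethyl)-2H-pyran-2-one
Product: 6 (R)-4-(benzyloxy)-6-(2-hydroxy-2-phenylpent-4-en-1-yl)-2H-pyran-2-one
Conditions: allyl-B(OiPr)2 (1.5 equiv), (S)-3,3′-Br2-BINOL (15 mol%), PhCF3/toluene, −35 °C; H2O
Reagents that add atoms: allyldiisopropoxyborane, C=CCB(OC(C)C)OC(C)C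
Why: Chiral-diol-catalysed asymmetric allylboration of an aryl ketone proceeds through a closed six-membered chair transition state with phenyl as the large group, so Si-face delivery should set the tertiary carbinol (the later C3) as R, and the non-basic reagent should leave the acidic CH2 between ketone and pyrone alone.

Step 4
Reactants: 6 (R)-4-(benzyloxy)-6-(2-hydroxy-2-phenylpent-4-en-1-yl)-2H-pyran-2-one
Product: 8 (S)-4-[4-(benzyloxy)-2-oxo-2H-pyran-6-yl]-3-hydroxy-3-phenylbutanal, via triol 7 (not isolated)
Conditions: OsO4 (2 mol%), NaIO4 (4 equiv), 2,6-lutidine, dioxane/H2O, rt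
Reagents that add atoms: osmium tetroxide, O=[Os](=O)(=O)=O; sodium periodate, [Na+].[O-]I(=O)(=O)=O (reoxidant that returns the oxygen to osmium)
Why: Lemieux–Johnson cleavage, in which OsO4 should dihydroxylate the isolated terminal alkene faster than the conjugated pyrone double bonds and periodate cleaves the diol, the lutidine buffer keeping the tertiary β-hydroxy aldehyde from dehydration and retro-aldol cleavage.

Step 5
Reactants: 8 (S)-4-[4-(benzyloxy)-2-oxo-2H-pyran-6-yl]-3-hydroxy-3-phenylbutanal
Product: 9 (S)-4-[4-(benzyloxy)-2-oxo-2H-pyran-6-yl]-3-hydroxy-3-phenylbutanoic acid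
Conditions: NaClO2, NaH2PO4, 2-methyl-2-butene, t-BuOH/H2O, 0 °C → rt
Reagents that add atoms: sodium chlorite, [Na+].[O-]Cl=O
Why: Pinnick oxidation should convert the aldehyde into the acid under weakly acidic conditions that spare the tertiary alcohol, the benzyl ether and the pyrone, the alkene scavenger removing HOCl before it can chlorinate the pyrone.

Step 6
Reactants: 9 (S)-4-[4-(benzyloxy)-2-oxo-2H-pyran-6-yl]-3-hydroxy-3-phenylbutanoic acid
Product: 11 (S)-4-[4-(benzyloxy)-2-oxo-2H-pyran-6-yl]-3-hydroxy-N-methoxy-N-methyl-3-phenylbutanamide, via acyl imidazolide 10 (not isolated)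
Conditions: 1,1′-carbonyldiimidazole, THF, rt; then MeNH(OMe)·HCl, rt
Reagents that add atoms: N,O-dimethylhydroxylamine hydrochloride, CNOC.Cl
Why: Carboxyl activation as the acyl imidazolide and aminolysis (Weinreb amide synthesis) should leave the hindered tertiary hydroxyl untouched and installs a C1 acyl group that accepts exactly one aryl anion.

Step 7
Reactants: 11 (S)-4-[4-(benzyloxy)-2-oxo-2H-pyran-6-yl]-3-hydroxy-N-methoxy-N-methyl-3-phenylbutanamide; 12 1-(benzyloxy)-3-bromobenzene
Product: 17 (3R,4R)-8-(benzyloxy)-4-[4-(benzyloxy)-2-oxo-2H-pyran-6-yl]-3-hydroxy-3-phenyl-3,4-dihydronaphthalen-1(2H)-one, via dilithio dianion 13 (not isolated), via 3-(benzyloxy)benzyne 14 (not isolated), via C8a aryllithium 15 (not isolated), via ring-closed trilithio hemiaminalate 16 (not isolated)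
Conditions: LiN(iPr)2 (2.05 equiv), THF, −78 °C; 12 (1.3 equiv); lithium 2,2,6,6-tetramethylpiperidide (2.5 equiv, from the amine and n-BuLi) added slowly, −78 → −45 °C; AcOH, −78 °C
Reagents that add atoms: none
Why: Two equivalents of LiN(iPr)2 convert 11 into the alkoxide/C4 carbanion 13 (C4–H is the vinylogous α-position of the pyrone lactone), the lithium piperidide lithiates 12 between Br and OBn and loss of LiBr gives aryne 14, to which the C4 carbanion adds at the aryne carbon remote from the benzyloxy group because this places the new carbanion at C8a next to the inductively withdrawing C8 oxygen. The C8a aryllithium 15 then attacks the Weinreb carbonyl C1 in a 6-exo-trig acyl addition that closes ring B and is held as the chelated N,O-hemiaminalate, so no ketone is exposed to base. The closest known reaction type is the anionic aryne annulation, in which a carbanion adds to an aryne and the aryl anion is acylated by a pendant ester or amide (a Parham-type cyclization fed by an aryne). Excess amide base re-lithiates the now doubly activated C4–H to give 16, and C4 is set on the acetic acid quench: allylic 1,3-strain with the exocyclic pyrone should place the C3 phenyl axial, so protonation anti to it should give the 3,4-trans (3R,4R) isomer, which also has the pyrone pseudo-axial and free of the peri clash with C5–H. The selectivities needed are the regiochemistry of aryne addition (secured by the C8 oxygen), arylation at the exocyclic C4 and not at a pyrone ring carbon (the usual site of alkylation and acylation of this dienolate) and attack of C8a on C1 and not on the lactone (only C1 is within reach for a six-membered ring). C3 is carried unchanged from 11, and retro-aldol cleavage of 13 should be held back by the low temperature and by the charge already present at C4.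

Step 8
Reactants: 17 (3R,4R)-8-(benzyloxy)-4-[4-(benzyloxy)-2-oxo-2H-pyran-6-yl]-3-hydroxy-3-phenyl-3,4-dihydronaphthalen-1(2H)-one
Product: 18 wailupemycin F, (3R,4R)-3,8-dihydroxy-4-(4-hydroxy-2-oxo-2H-pyran-6-yl)-3-phenyl-3,4-dihydronaphthalen-1(2H)-one
Conditions: H2 (1 atm), Pd on carbon (Pd/C, 10 wt%), EtOAc/MeOH, rt
Reagents that add atoms: none
Why: Hydrogenolysis of the aryl benzyl ether and of the vinylogous benzyl ester under neutral conditions should free both hydroxyls without touching the chelated aryl ketone, the tertiary carbinol or the C3 and C4 stereocentres.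

Step 9
Reactants: 18 wailupemycin F (a portion of the material)
Product: 19 wailupemycin G, 6-(4,5-dihydroxy-2-phenylnaphthalen-1-yl)-4-hydroxy-2H-pyran-2-one
Conditions: TsOH·H2O (cat.), dioxane, 60 °C, argon
Reagents that add atoms: none
Why: Acid-catalysed β-elimination of the tertiary benzylic hydroxyl (dehydration of the aldol unit) followed by tautomerisation should aromatise ring B to the naphthalene-1,8-diol pattern, which deliberately removes both stereocentres.

Step 10
Reactants: 18 wailupemycin F; 19 wailupemycin G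
Product: 22 wailupemycin I (target), via Mannich base 20 (not isolated), via 3-methylene-pyrandione 21 (not isolated)
Conditions: CH2(NMe2)2 (1.0 equiv), AcOH (2 equiv), MeCN, 0 °C; then 19 (1.2 equiv), 40 °C, argon
Reagents that add atoms: bis(dimethylamino)methane, CN(C)CN(C)C
Why: Mannich aminomethylation at C3 of the 4-hydroxy-2-pyrone of 18, elimination of dimethylamine to the 3-methylene-pyran-2,4-dione 21 and Michael addition of the pyrone of 19 (Knoevenagel–Michael-type methylene bridging) should give the unsymmetrical bis-pyronylmethane, and 18 is the partner that is activated because its chelated phenol ring is far less reactive toward the iminium ion than the naphthalenediol of 19.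

**Compound list**

1 | 4-hydroxy-6-methyl-2H-pyran-2-one | Cc1cc(O)cc(=O)o1 | starting material
2 | 4-(benzyloxy)-6-methyl-2H-pyran-2-one | Cc1cc(OCc2ccccc2)cc(=O)o1 | intermediate
3 | methyl benzoate | COC(=O)c1ccccc1 | starting material
4 | [4-(benzyloxy)-2-oxo-2H-pyran-6-yl]methyllithium (pyrone dienolate drawn in its C-lithio form; not isolated) | [Li]Cc1cc(OCc2ccccc2)cc(=O)o1 | intermediate
5 | 4-(benzyloxy)-6-(2-oxo-2-phenylethyl)-2H-pyran-2-one | O=C(Cc1cc(OCc2ccccc2)cc(=O)o1)c1ccccc1 | intermediate
6 | (R)-4-(benzyloxy)-6-(2-hydroxy-2-phenylpent-4-en-1-yl)-2H-pyran-2-one | C=CC[C@](O)(c1ccccc1)Cc1cc(OCc2ccccc2)cc(=O)o1 | intermediate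
7 | 4-(benzyloxy)-6-[(2R)-2,4,5-trihydroxy-2-phenylpentyl]-2H-pyran-2-one (both epimers at the new secondary carbinol; not isolated) | OCC(O)C[C@](O)(c1ccccc1)Cc1cc(OCc2ccccc2)cc(=O)o1 | intermediate
8 | (S)-4-[4-(benzyloxy)-2-oxo-2H-pyran-6-yl]-3-hydroxy-3-phenylbutanal | O=CC[C@](O)(c1ccccc1)Cc1cc(OCc2ccccc2)cc(=O)o1 | intermediate
9 | (S)-4-[4-(benzyloxy)-2-oxo-2H-pyran-6-yl]-3-hydroxy-3-phenylbutanoic acid | OC(=O)C[C@](O)(c1ccccc1)Cc1cc(OCc2ccccc2)cc(=O)o1 | intermediate
10 | (S)-4-[4-(benzyloxy)-2-oxo-2H-pyran-6-yl]-3-hydroxy-1-(1H-imidazol-1-yl)-3-phenylbutan-1-one (not isolated) | O=C(C[C@](O)(c1ccccc1)Cc1cc(OCc2ccccc2)cc(=O)o1)n1ccnc1 | intermediate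
11 | (S)-4-[4-(benzyloxy)-2-oxo-2H-pyran-6-yl]-3-hydroxy-N-methoxy-N-methyl-3-phenylbutanamide | CON(C)C(=O)C[C@](O)(c1ccccc1)Cc1cc(OCc2ccccc2)cc(=O)o1 | intermediate
12 | 1-(benzyloxy)-3-bromobenzene | Brc1cccc(OCc2ccccc2)c1 | starting material
13 | dilithio derivative of 11: lithium alkoxide at C3 and C4 carbanion delocalised into the pyrone, drawn C-lithiated; C3 configured as in 11 (not isolated) | CON(C)C(=O)C[C@](O[Li])(c1ccccc1)C([Li])c1cc(OCc2ccccc2)cc(=O)o1 | intermediate
14 | 3-(benzyloxy)benzyne, 1-(benzyloxy)-2,3-didehydrobenzene (not isolated) | C1#CC(OCc2ccccc2)=CC=C1 | intermediate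
15 | lithium alkoxide of (3R)-4-[3-(benzyloxy)-2-lithiophenyl]-4-[4-(benzyloxy)-2-oxo-2H-pyran-6-yl]-3-hydroxy-N-methoxy-N-methyl-3-phenylbutanamide, both C4 epimers (not isolated) | CON(C)C(=O)C[C@](O[Li])(c1ccccc1)C(c1cc(OCc2ccccc2)cc(=O)o1)c1cccc(OCc2ccccc2)c1[Li] | intermediate
16 | ring-closed trilithio species: lithium N,O-hemiaminalate at C1, lithium alkoxide at C3, C4 carbanion delocalised into the pyrone, drawn C-lithiated; C3 configured as in 17, C1 undefined (not isolated) | CON(C)C1(O[Li])C[C@](O[Li])(c2ccccc2)C([Li])(c2cc(OCc3ccccc3)cc(=O)o2)c2cccc(OCc3ccccc3)c21 | intermediate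
17 | (3R,4R)-8-(benzyloxy)-4-[4-(benzyloxy)-2-oxo-2H-pyran-6-yl]-3-hydroxy-3-phenyl-3,4-dihydronaphthalen-1(2H)-one | O=C1C[C@](O)(c2ccccc2)[C@H](c2cc(OCc3ccccc3)cc(=O)o2)c2cccc(OCc3ccccc3)c21 | intermediate
18 | wailupemycin F, (3R,4R)-3,8-dihydroxy-4-(4-hydroxy-2-oxo-2H-pyran-6-yl)-3-phenyl-3,4-dihydronaphthalen-1(2H)-one | O=C1C[C@](O)(c2ccccc2)[C@H](c2cc(O)cc(=O)o2)c2cccc(O)c21 | intermediate
19 | wailupemycin G, 6-(4,5-dihydroxy-2-phenylnaphthalen-1-yl)-4-hydroxy-2H-pyran-2-one | Oc1cc(-c2c(-c3ccccc3)cc(O)c3c(O)cccc23)oc(=O)c1 | intermediate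
20 | (3R,4R)-4-{3-[(dimethylamino)methyl]-4-hydroxy-2-oxo-2H-pyran-6-yl}-3,8-dihydroxy-3-phenyl-3,4-dihydronaphthalen-1(2H)-one (not isolated) | O=C1C[C@](O)(c2ccccc2)[C@H](c2cc(O)c(CN(C)C)c(=O)o2)c2cccc(O)c21 | intermediate
21 | (3R,4R)-3,8-dihydroxy-4-(3-methylidene-2,4-dioxo-3,4-dihydro-2H-pyran-6-yl)-3-phenyl-3,4-dihydronaphthalen-1(2H)-one (not isolated) | O=C1C[C@](O)(c2ccccc2)[C@H](C2=CC(=O)C(=C)C(=O)O2)c2cccc(O)c21 | intermediate
22 | wailupemycin I, (3R,4R)-4-[3-({6-(4,5-dihydroxy-2-phenylnaphthalen-1-yl)-4-hydroxy-2-oxo-2H-pyran-3-yl}methyl)-4-hydroxy-2-oxo-2H-pyran-6-yl]-3,8-dihydroxy-3-phenyl-3,4-dihydronaphthalen-1(2H)-one | O=C1C[C@](O)(c2ccccc2)[C@H](c2cc(O)c(Cc3c(O)cc(-c4c(-c5ccccc5)cc(O)c5c(O)cccc45)oc3=O)c(=O)o2)c2cccc(O)c21 | target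

**Step count.** Total: 10 steps. Longest linear sequence: 10 steps (steps 1 to 10 lie on one line, because 19 is made from 18).

**Steps most likely to fail**

Step 7. The C8a aryl anion may be protonated, by amine or by the acidic C4–H of material that has already reacted, before it reaches the amide. The neopentyl-like C4 carbanion may add so slowly that the aryne is consumed by the lithium amide or by [4+2] addition to a pyrone ring. The dianion may cleave by retro-aldol reaction on warming, and protonation at C4 may be unselective. The fallback sets out from 11 and comes back at 17; it separates the arylation from the ring closure. The dianion of 11 (LiN(iPr)2, THF, −78 °C) is arylated at C4 with the diaryliodonium salt [3-(benzyloxy)-2-bromophenyl](2,4,6-trimethoxyphenyl)iodonium 4-methylbenzenesulfonate F1, which is prepared beforehand from 1-(benzyloxy)-2-bromo-3-iodobenzene (mCPBA, TsOH, then 1,3,5-trimethoxybenzene). This should give the o-bromoaryl amide (3R)-4-[3-(benzyloxy)-2-bromophenyl]-4-[4-(benzyloxy)-2-oxo-2H-pyran-6-yl]-3-hydroxy-N-methoxy-N-methyl-3-phenylbutanamide F2 as a mixture of C4 epimers. F2 is deprotonated twice with LiN(iPr)2 (OH and C4–H) and treated with t-BuLi at −100 °C; the aryllithium from bromine–lithium exchange closes onto the Weinreb amide (Parham cyclization), and the same acetic acid quench should return 17.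

Step 3. The addition may be slow and the facial selectivity poor, because ketone 5 is partly enolised and its enol can bind boron outside the chiral-diol pathway. The fallback sets out from 5 and comes back at 9, so it also replaces steps 4 and 5. Reformatsky addition of ethyl bromoacetate (Zn, THF) should give racemic ethyl 4-[4-(benzyloxy)-2-oxo-2H-pyran-6-yl]-3-hydroxy-3-phenylbutanoate F3. Hydrolysis with LiOH gives the racemic acid 4-[4-(benzyloxy)-2-oxo-2H-pyran-6-yl]-3-hydroxy-3-phenylbutanoic acid F4. The acid is resolved by crystallisation of the 1-phenylethylammonium salt of the (S)-acid F5 (the amine is used as a single enantiomer, chosen so that this salt is the less soluble one), and acidification returns 9.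

Step 10. The aminomethyl group may be transferred between the two pyrones (retro-Mannich exchange), so that symmetrical bis-pyrones form. A naphthol carbon of 19 may be aminomethylated, and the amine may promote dehydration of the β-hydroxy ketone of 18 or epimerisation at C4. The fallback sets out from 18 and 19 and comes back at 22. It is an undirected Knoevenagel–Michael condensation of 18 and 19 with one equivalent of aqueous formaldehyde in EtOH/H2O at rt without amine, followed by chromatographic separation of 22 from the two symmetrical dimers; it makes no new compound.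

**Further compounds**

F1 | step 7 | [3-(benzyloxy)-2-bromophenyl](2,4,6-trimethoxyphenyl)iodonium 4-methylbenzenesulfonate | COc1cc(OC)c([I+]c2cccc(OCc3ccccc3)c2Br)c(OC)c1.Cc1ccc(cc1)S(=O)(=O)[O-]
F2 | step 7 | (3R)-4-[3-(benzyloxy)-2-bromophenyl]-4-[4-(benzyloxy)-2-oxo-2H-pyran-6-yl]-3-hydroxy-N-methoxy-N-methyl-3-phenylbutanamide (both C4 epimers) | CON(C)C(=O)C[C@](O)(c1ccccc1)C(c1cc(OCc2ccccc2)cc(=O)o1)c1cccc(OCc2ccccc2)c1Br
F3 | step 3 | ethyl 4-[4-(benzyloxy)-2-oxo-2H-pyran-6-yl]-3-hydroxy-3-phenylbutanoate (racemic) | CCOC(=O)CC(O)(c1ccccc1)Cc1cc(OCc2ccccc2)cc(=O)o1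
F4 | step 3 | 4-[4-(benzyloxy)-2-oxo-2H-pyran-6-yl]-3-hydroxy-3-phenylbutanoic acid (racemic) | OC(=O)CC(O)(c1ccccc1)Cc1cc(OCc2ccccc2)cc(=O)o1
F5 | step 3 | 1-phenylethylammonium (S)-4-[4-(benzyloxy)-2-oxo-2H-pyran-6-yl]-3-hydroxy-3-phenylbutanoate (the SMILES omits the configuration of the amine) | CC([NH3+])c1ccccc1.[O-]C(=O)C[C@](O)(c1ccccc1)Cc1cc(OCc2ccccc2)cc(=O)o1
F0 | step 10 | none | none
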